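**Plan**
- Target: (7S,8S)-threo-guaiacylglycerol 8-O-(4-hydroxy-2,6-dimethoxyphenyl) ether. C7 is the benzylic carbinol on guaiacyl ring A, C8 is the CH bearing the ring B aryloxy group, and C9 is CH2OH. C7-OH and C8-OAr are syn along the zigzag Ar–C7–C8–C9.
- Retrosynthetic cuts, in order: the two phenolic O–H become O–benzyl. C9 is raised from CH2OH to an N-acyloxazolidinone. C7–C8 is cut by a retro-aldol into O-benzylvanillin and an N-(aryloxyacetyl)oxazolidinone. Then N–C9, O–C8 and the ring B C4–O bond are cut back to (R)-4-benzyloxazolidin-2-one, methyl bromoacetate and syringaldehyde.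
- Enabling feature: C8 carries the ring B aryloxy oxygen and lies next to C9. With C9 at the acyl level, C8 is a glycolate-type α-carbon that gives one (Z)-boron enolate. C7, the carbinol carbon on ring A, is the former CHO carbon of a vanillin ether.
- Forward order (no ring is formed): the ring B half is built in five steps (O-alkylation, CHO to OH by Baeyer–Villiger oxidation, benzylation, saponification, N-acylation). It is joined to the ring A half by the aldol, then C9 is reduced and both benzyl groups are removed.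
- Stereochemistry: C7 and C8 are both set in the aldol. The relative configuration comes from the enolate geometry in a closed chair, and the absolute configuration from the (R)-4-benzyl auxiliary. No later step touches either center.

Key step: step 6

Assumption: the SMILES is read as 7S,8S (threo), and compounds 1, 2, 8 and 11 are taken as commercial.

**Step 1**
Reactants: 1 syringaldehyde (4-hydroxy-3,5-dimethoxybenzaldehyde); 2 methyl bromoacetate
Product: 3 methyl 2-(4-formyl-2,6-dimethoxyphenoxy)acetate
Conditions: K2CO3, DMF, rt to 60 °C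
Reagents that add atoms: none
Why: Williamson ether synthesis: the phenoxide of 1, readily formed because of the para formyl group, displaces bromide from the unhindered, carbonyl-activated primary bromide 2 by SN2 despite its two ortho methoxy groups, and no stereocenter is created.

**Step 2**
Reactants: 3 methyl 2-(4-formyl-2,6-dimethoxyphenoxy)acetate
Product: 5 methyl 2-(4-hydroxy-2,6-dimethoxyphenoxy)acetate, via aryl formate 4 (not isolated)
Conditions: mCPBA, CH2Cl2, 0 °C to rt; aq. Na2S2O3/NaHCO3 wash; then K2CO3 (cat.), MeOH, N2, 0 °C to rt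
Reagents that add atoms: mCPBA, O=C(OO)c1cccc(Cl)c1
Why: Baeyer–Villiger oxidation of an electron-rich benzaldehyde (Dakin-type outcome): in the Criegee adduct the 4-alkoxy-3,5-dimethoxyphenyl group migrates in preference to hydride, and the aryl formate 4 is far more labile to base-catalysed methanolysis than the alkyl ester, whose exchange with methanol is degenerate.

**Step 3**
Reactants: 5 methyl 2-(4-hydroxy-2,6-dimethoxyphenoxy)acetate
Product: 6 methyl 2-(4-benzyloxy-2,6-dimethoxyphenoxy)acetate
Conditions: BnBr, K2CO3, DMF, rt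
Reagents that add atoms: benzyl bromide, BrCc1ccccc1
Why: Williamson benzylation of the only free, unhindered phenol; the benzyl ether masks the acidic OH against Bu2BOTf and bases and is removed in the last step together with that of ring A.

**Step 4**
Reactants: 6 methyl 2-(4-benzyloxy-2,6-dimethoxyphenoxy)acetate
Product: 7 2-(4-benzyloxy-2,6-dimethoxyphenoxy)acetic acid
Conditions: LiOH, THF/H2O, 0 °C to rt; then 1 M HCl
Reagents that add atoms: lithium hydroxide, [Li+].[OH-] (supplies the new carboxyl oxygen)
Why: Saponification (BAc2 ester hydrolysis) of an unhindered methyl ester, to which the aryl, benzyl and methyl ethers are inert.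

**Step 5**
Reactants: 7 2-(4-benzyloxy-2,6-dimethoxyphenoxy)acetic acid; 8 (R)-4-benzyloxazolidin-2-one
Product: 10 (R)-4-benzyl-3-[2-(4-benzyloxy-2,6-dimethoxyphenoxy)acetyl]oxazolidin-2-one, via mixed pivalic anhydride 9 (not isolated)
Conditions: PivCl, Et3N, THF, −20 °C; then LiCl, 8, −20 °C to rt
Reagents that add atoms: pivaloyl chloride, CC(C)(C)C(=O)Cl (its acyl group is held only in intermediate 9)
Why: N-Acylation of an oxazolidinone by the mixed pivalic anhydride method (LiCl/Et3N variant): the nitrogen of 8 attacks the less hindered aryloxyacetyl carbonyl of 9, and the C4 stereocenter of 8 is not involved.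

**Step 6**
Reactants: 10 (R)-4-benzyl-3-[2-(4-benzyloxy-2,6-dimethoxyphenoxy)acetyl]oxazolidin-2-one; 11 4-benzyloxy-3-methoxybenzaldehyde (O-benzylvanillin)
Product: 14 (R)-4-benzyl-3-[(2R,3S)-3-(4-benzyloxy-3-methoxyphenyl)-2-(4-benzyloxy-2,6-dimethoxyphenoxy)-3-hydroxypropanoyl]oxazolidin-2-one, via Z-dibutylboron enolate 12 (not isolated), via dibutylboron aldolate 13 (not isolated)
Conditions: Bu2BOTf, i-Pr2NEt, CH2Cl2, −78 to 0 °C; 11, −78 to 0 °C; then pH 7 buffer, MeOH, 30% H2O2, 0 °C
Reagents that add atoms: dibutylboron triflate, CCCCB(CCCC)OS(=O)(=O)C(F)(F)F (its Bu2B group is held only in intermediates 12 and 13)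
Why: Bu2BOTf/i-Pr2NEt enolises imide 10 softly to the single (Z)-boron enolate 12 (aryloxy oxygen cis to O–B, the E form being excluded by A(1,3) strain against the auxiliary), aldehyde 11 then coordinates to boron and C7–C8 forms through a closed six-membered Zimmerman–Traxler chair to give aldolate 13, which the buffered H2O2 work-up converts into 14. The closest known reaction type is the Evans syn aldol of boron enolates of N-(alkoxyacetyl)- and N-(aryloxyacetyl)oxazolidinones (glycolate aldol) with aromatic aldehydes. No ring of the target is closed, the boron-containing chair being a transient array only. C7 relative to C8: the Z geometry together with the equatorial aryl group of 11 in the chair places C7-OH and C8-OAr syn along Ar–C7–C8–C9, which is the threo relation of the target. C8 absolute: in the reacting rotamer the imide and enolate C–O dipoles are opposed and the C4 benzyl group of the (R)-auxiliary shields one enolate face, so 11 is taken up at the other face and 14 is expected as the 2R,3S isomer, which reads 7S,8S once C9 has become CH2OH. The step needs syn/anti selectivity, facial selectivity and cross- rather than self-reaction: the short B–O bonds and the single enolate geometry secure the first two, and the non-enolisable aldehyde 11 together with the benzyl ethers on both phenols (no free ArOH to bind boron or to open a quinone-methide path at C7) secures the last.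

**Step 7**
Reactants: 14 (R)-4-benzyl-3-[(2R,3S)-3-(4-benzyloxy-3-methoxyphenyl)-2-(4-benzyloxy-2,6-dimethoxyphenoxy)-3-hydroxypropanoyl]oxazolidin-2-one
Product: 15 (1S,2S)-1-(4-benzyloxy-3-methoxyphenyl)-2-(4-benzyloxy-2,6-dimethoxyphenoxy)propane-1,3-diol
Conditions: NaBH4, THF/H2O (4:1), 0 °C to rt
Reagents that add atoms: none
Why: Reductive cleavage of an N-acyloxazolidinone with borohydride: hydride attacks the more electrophilic exocyclic imide carbonyl, the auxiliary 8 leaves and the aldehyde so formed is reduced at once to the C9 alcohol, so C7 and C8 keep their configuration (the descriptor at C8 changes from R to S only because C9 falls in CIP rank).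

**Step 8**
Reactants: 15 (1S,2S)-1-(4-benzyloxy-3-methoxyphenyl)-2-(4-benzyloxy-2,6-dimethoxyphenoxy)propane-1,3-diol
Product: 16 (1S,2S)-1-(4-hydroxy-3-methoxyphenyl)-2-(4-hydroxy-2,6-dimethoxyphenoxy)propane-1,3-diol (target)
Conditions: H2 (1 atm), 10% Pd/C, EtOAc/EtOH, rt, stopped after uptake of two equivalents
Reagents that add atoms: none
Why: Catalytic hydrogenolysis of two aryl benzyl ethers: the primary O-benzyl C–O bonds are cleaved much faster on Pd/C in a neutral, acid-free solvent than the secondary C7–OH bond or the C8–OAr ether, and neutral conditions give the p-hydroxybenzylic alcohol no path to epimerise through a quinone methide.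

**Compound list**
1 | syringaldehyde (4-hydroxy-3,5-dimethoxybenzaldehyde) | COc1cc(C=O)cc(OC)c1O | starting material
2 | methyl bromoacetate | COC(=O)CBr | starting material
3 | methyl 2-(4-formyl-2,6-dimethoxyphenoxy)acetate | COC(=O)COc1c(OC)cc(C=O)cc1OC | intermediate
4 | methyl 2-(4-formyloxy-2,6-dimethoxyphenoxy)acetate (aryl formate, not isolated) | COC(=O)COc1c(OC)cc(OC=O)cc1OC | intermediate
5 | methyl 2-(4-hydroxy-2,6-dimethoxyphenoxy)acetate | COC(=O)COc1c(OC)cc(O)cc1OC | intermediate
6 | methyl 2-(4-benzyloxy-2,6-dimethoxyphenoxy)acetate | COC(=O)COc1c(OC)cc(OCc2ccccc2)cc1OC | intermediate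
7 | 2-(4-benzyloxy-2,6-dimethoxyphenoxy)acetic acid | OC(=O)COc1c(OC)cc(OCc2ccccc2)cc1OC | intermediate
8 | (R)-4-benzyloxazolidin-2-one | O=C1N[C@H](Cc2ccccc2)CO1 | starting material
9 | 2-(4-benzyloxy-2,6-dimethoxyphenoxy)acetic pivalic anhydride (not isolated) | CC(C)(C)C(=O)OC(=O)COc1c(OC)cc(OCc2ccccc2)cc1OC | intermediate
10 | (R)-4-benzyl-3-[2-(4-benzyloxy-2,6-dimethoxyphenoxy)acetyl]oxazolidin-2-one | O=C(COc1c(OC)cc(OCc2ccccc2)cc1OC)N1[C@H](Cc2ccccc2)COC1=O | intermediate
11 | 4-benzyloxy-3-methoxybenzaldehyde (O-benzylvanillin) | COc1cc(C=O)ccc1OCc1ccccc1 | starting material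
12 | (Z)-dibutylboron enolate of 10, aryloxy group cis to O–BBu2 (not isolated) | CCCCB(CCCC)O/C(=C\Oc1c(OC)cc(OCc2ccccc2)cc1OC)N1[C@H](Cc2ccccc2)COC1=O | intermediate
13 | dibutylboron aldolate, the C7–O–BBu2 derivative of 14 (not isolated) | COc1cc([C@H](OB(CCCC)CCCC)[C@H](C(=O)N2[C@H](Cc3ccccc3)COC2=O)Oc2c(OC)cc(OCc3ccccc3)cc2OC)ccc1OCc1ccccc1 | intermediate
14 | (R)-4-benzyl-3-[(2R,3S)-3-(4-benzyloxy-3-methoxyphenyl)-2-(4-benzyloxy-2,6-dimethoxyphenoxy)-3-hydroxypropanoyl]oxazolidin-2-one | COc1cc([C@H](O)[C@H](C(=O)N2[C@H](Cc3ccccc3)COC2=O)Oc2c(OC)cc(OCc3ccccc3)cc2OC)ccc1OCc1ccccc1 | intermediate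
15 | (1S,2S)-1-(4-benzyloxy-3-methoxyphenyl)-2-(4-benzyloxy-2,6-dimethoxyphenoxy)propane-1,3-diol | COc1cc([C@H](O)[C@H](CO)Oc2c(OC)cc(OCc3ccccc3)cc2OC)ccc1OCc1ccccc1 | intermediate
16 | (1S,2S)-1-(4-hydroxy-3-methoxyphenyl)-2-(4-hydroxy-2,6-dimethoxyphenoxy)propane-1,3-diol | COc1cc([C@H](O)[C@H](CO)Oc2c(OC)cc(O)cc2OC)ccc1O | target

Total step count: 8. Longest linear sequence: 8 steps (1 to 16). Compounds 2, 8 and 11 enter as purchased materials.

**Steps most likely to fail**

**Step 6.**
- Risk: the hindered aryloxy enolate may add only sluggishly to the electron-rich, weakly electrophilic aldehyde. Retro-aldol equilibration on warming would then erode facial and syn/anti selectivity.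
- Fallback (sets out from 6 and 11, returns at 15): bond formation and stereocontrol are separated.
- The lithium enolate of ester 6 (LDA, THF, −78 °C) is added to 11. This gives, without stereocontrol, racemic methyl 3-(4-benzyloxy-3-methoxyphenyl)-2-(4-benzyloxy-2,6-dimethoxyphenoxy)-3-hydroxypropanoate F1 as a diastereomer mixture.
- Dess–Martin oxidation converts it into the configurationally labile β-keto ester methyl 3-(4-benzyloxy-3-methoxyphenyl)-2-(4-benzyloxy-2,6-dimethoxyphenoxy)-3-oxopropanoate F2.
- Noyori-type asymmetric transfer hydrogenation under dynamic kinetic resolution follows (RuCl[(R,R)-TsDPEN](p-cymene), HCO2H/Et3N 5:2). The catalyst antipode is chosen by analogy with the facial rule for aryl ketones.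
- This should funnel both enantiomers of F2 into the syn ester methyl (2R,3S)-3-(4-benzyloxy-3-methoxyphenyl)-2-(4-benzyloxy-2,6-dimethoxyphenoxy)-3-hydroxypropanoate F3.
- LiAlH4 (THF, 0 °C) reduces F3 to 15.

**Step 7.**
- Risk: retro-aldol fragmentation of the β-hydroxy imide in the basic borohydride medium, epimerisation at C8 at the transient aldehyde stage, or hydride attack at the ring carbamate carbonyl with opening of the oxazolidinone.
- Fallback (sets out from 14, returns at 15): the auxiliary is removed hydrolytically and the reduction is done on the acid.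
- LiOH/H2O2 (THF/H2O, 0 °C, Na2SO3 quench) attacks the exocyclic carbonyl selectively. It gives (2R,3S)-3-(4-benzyloxy-3-methoxyphenyl)-2-(4-benzyloxy-2,6-dimethoxyphenoxy)-3-hydroxypropanoic acid F4.
- BH3·THF (0 °C to rt) reduces F4 chemoselectively and under non-basic conditions to 15.

**Step 8.**
- Risk: over-reduction with hydrogenolytic loss of the C7 benzylic hydroxyl group, incomplete cleavage of one benzyl ether, or epimerisation at C7 through a quinone methide if traces of acid are present once the ring A phenol is free.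
- Fallback (sets out from 5, returns at 16): the reductive deprotection is designed out by exchanging benzyl for allyl.
- Phenol 5 is O-allylated (allyl bromide, K2CO3, DMF) to methyl 2-(4-allyloxy-2,6-dimethoxyphenoxy)acetate F5.
- F5 is saponified (LiOH) to 2-(4-allyloxy-2,6-dimethoxyphenoxy)acetic acid F6.
- F6 is coupled with 8 (PivCl, Et3N, LiCl) to (R)-3-[2-(4-allyloxy-2,6-dimethoxyphenoxy)acetyl]-4-benzyloxazolidin-2-one F7.
- The boron aldol of step 6, run on F7 with commercial 4-allyloxy-3-methoxybenzaldehyde F8, should give (R)-3-[(2R,3S)-3-(4-allyloxy-3-methoxyphenyl)-2-(4-allyloxy-2,6-dimethoxyphenoxy)-3-hydroxypropanoyl]-4-benzyloxazolidin-2-one F9.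
- NaBH4 (THF/H2O) gives (1S,2S)-1-(4-allyloxy-3-methoxyphenyl)-2-(4-allyloxy-2,6-dimethoxyphenoxy)propane-1,3-diol F10.
- Pd(PPh3)4 (cat.) with morpholine in THF at rt (Tsuji–Trost deallylation) transfers both allyl groups to the amine. This gives 16 under neutral, non-reductive conditions.

**Further compounds**
F1 | step 6 | methyl 3-(4-benzyloxy-3-methoxyphenyl)-2-(4-benzyloxy-2,6-dimethoxyphenoxy)-3-hydroxypropanoate (racemic diastereomer mixture) | COC(=O)C(Oc1c(OC)cc(OCc2ccccc2)cc1OC)C(O)c1ccc(OCc2ccccc2)c(OC)c1
F2 | step 6 | methyl 3-(4-benzyloxy-3-methoxyphenyl)-2-(4-benzyloxy-2,6-dimethoxyphenoxy)-3-oxopropanoate (racemic, labile at C2) | COC(=O)C(Oc1c(OC)cc(OCc2ccccc2)cc1OC)C(=O)c1ccc(OCc2ccccc2)c(OC)c1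
F3 | step 6 | methyl (2R,3S)-3-(4-benzyloxy-3-methoxyphenyl)-2-(4-benzyloxy-2,6-dimethoxyphenoxy)-3-hydroxypropanoate | COc1cc([C@H](O)[C@H](C(=O)OC)Oc2c(OC)cc(OCc3ccccc3)cc2OC)ccc1OCc1ccccc1
F4 | step 7 | (2R,3S)-3-(4-benzyloxy-3-methoxyphenyl)-2-(4-benzyloxy-2,6-dimethoxyphenoxy)-3-hydroxypropanoic acid | COc1cc([C@H](O)[C@H](C(=O)O)Oc2c(OC)cc(OCc3ccccc3)cc2OC)ccc1OCc1ccccc1
F5 | step 8 | methyl 2-(4-allyloxy-2,6-dimethoxyphenoxy)acetate | COC(=O)COc1c(OC)cc(OCC=C)cc1OC
F6 | step 8 | 2-(4-allyloxy-2,6-dimethoxyphenoxy)acetic acid | OC(=O)COc1c(OC)cc(OCC=C)cc1OC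
F7 | step 8 | (R)-3-[2-(4-allyloxy-2,6-dimethoxyphenoxy)acetyl]-4-benzyloxazolidin-2-one | O=C(COc1c(OC)cc(OCC=C)cc1OC)N1[C@H](Cc2ccccc2)COC1=O
F8 | step 8 | 4-allyloxy-3-methoxybenzaldehyde | COc1cc(C=O)ccc1OCC=C
F9 | step 8 | (R)-3-[(2R,3S)-3-(4-allyloxy-3-methoxyphenyl)-2-(4-allyloxy-2,6-dimethoxyphenoxy)-3-hydroxypropanoyl]-4-benzyloxazolidin-2-one | COc1cc([C@H](O)[C@H](C(=O)N2[C@H](Cc3ccccc3)COC2=O)Oc2c(OC)cc(OCC=C)cc2OC)ccc1OCC=C
F10 | step 8 | (1S,2S)-1-(4-allyloxy-3-methoxyphenyl)-2-(4-allyloxy-2,6-dimethoxyphenoxy)propane-1,3-diol | COc1cc([C@H](O)[C@H](CO)Oc2c(OC)cc(OCC=C)cc2OC)ccc1OCC=C
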